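**Retrosynthetic overview**

1. Ring A is numbered C1 = C(Me)OH, C2 = CHOH, C3 = CH carrying the CH2 linker, C4 = CH carrying isopropenyl, then C5 and C6. The C1/C2 diol is traced back to enol silane 17 (C1–OSi, C1=C2): C2–O by Rubottom oxidation, C1 methyl/hydroxyl by axial sulfonium-ylide epoxidation of the C1 ketone and hydride opening.
2. Key disconnection: bonds C3–C4 and C5–C6 of ring A, by Diels–Alder reaction of (E)-2-silyloxydiene 14 with methyl vinyl ketone. It rests on this feature: the oxygenated C1 lies 1,4 and the linker-bearing C3 lies 1,2 to C4, whose isopropenyl group is a masked acetyl group. That is the orientation a 2-silyloxy-4-alkyl-1,3-diene and a vinyl ketone give.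
3. Diene 14 comes from Stille coupling of ring-B allylic chloride 9 with stannyl silyloxydiene 13.
4. Ring B comes from the same kind of cycloaddition (2-silyloxybutadiene + methyl vinyl ketone), then axial bromination of the enol silane, methyl addition anti to bromine, equilibration of the acetyl-bearing carbon, methylenation and allylic chlorination.
5. Order of ring formation: ring B first (step 2), ring A second (step 12).

Key step: step 12

Assumption (catalyst sense): the (R)-configured B-(o-tolyl) oxazaborolidinium triflimide is taken to give the (S)-adduct 3 in step 2, as its enone-binding model predicts. Steps 2 and 12 need opposite facial senses at the acetyl-bearing carbon, so step 12 uses the (S)-catalyst; the two are exchanged if the sense proves to be the reverse.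

**Route**

Step 1
Reactants: 1 methyl vinyl ketone (but-3-en-2-one)
Product: 2 2-(triisopropylsilyloxy)buta-1,3-diene
Conditions: TIPSOTf, Et3N, Et2O, 0 °C → rt
Reagents that add atoms: triisopropylsilyl trifluoromethanesulfonate, CC(C)[Si](C(C)C)(C(C)C)OS(=O)(=O)C(F)(F)F
Why: Soft enolisation and O-silylation of the enone at its only enolisable position (the methyl group) gives the cross-conjugated 2-silyloxydiene.

Step 2
Reactants: 2 2-(triisopropylsilyloxy)buta-1,3-diene; 1 methyl vinyl ketone
Product: 3 (S)-1-[4-(triisopropylsilyloxy)cyclohex-3-en-1-yl]ethan-1-one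
Conditions: (R)-3,3-diphenyl-1-(o-tolyl)tetrahydro-1H,3H-pyrrolo[1,2-c][1,3,2]oxazaborole (20 mol %), HNTf2 (20 mol %), CH2Cl2, −78 → −40 °C
Reagents that add atoms: none
Why: Catalytic enantioselective Diels–Alder reaction of a 2-silyloxydiene with an enone bound to a chiral boron cation; the silyloxy group sends the acetyl-bearing carbon para to C–O, and the catalyst shields one face of the bound s-trans enone and so sets the only stereocentre (S).

Step 3
Reactants: 3 (S)-1-[4-(triisopropylsilyloxy)cyclohex-3-en-1-yl]ethan-1-one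
Product: 4 (2R,4S)-4-acetyl-2-bromocyclohexan-1-one (bromine trans to acetyl)
Conditions: NBS, THF, −78 → −20 °C; aq NaHCO3 work-up
Reagents that add atoms: N-bromosuccinimide, BrN1C(=O)CCC1=O
Why: Electrophilic α-bromination of the enol silane is regiospecific at the enol carbon, and stereoelectronically preferred axial attack on the half-chair with equatorial acetyl puts bromine trans to the acetyl group, the arrangement an α-bromocyclohexanone also prefers at equilibrium in weakly polar media.

Step 4
Reactants: 4 (2R,4S)-4-acetyl-2-bromocyclohexan-1-one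
Product: 5 1-[(1S,3R,4S)-3-bromo-4-hydroxy-4-methylcyclohexyl]ethan-1-one (OH cis to Br, methyl trans to Br)
Conditions: MeMgBr (1.05 equiv), THF–Et2O, −78 °C; quench at −78 °C with water/pH 7 buffer
Reagents that add atoms: methylmagnesium bromide, C[Mg]Br
Why: Grignard 1,2-addition under polar Felkin–Anh (Cornforth) control: 4 reacts through the chair with axial C–Br, methyl enters axially anti to bromine and gives the cis-bromohydrin, while the inductively activated α-bromocyclohexanone carbonyl should be consumed well before the side-chain methyl ketone at −78 °C with one equivalent.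

Step 5
Reactants: 5 1-[(1S,3R,4S)-3-bromo-4-hydroxy-4-methylcyclohexyl]ethan-1-one
Product: 6 1-[(1S,3R,4S)-3-bromo-4-methyl-4-(triethylsilyloxy)cyclohexyl]ethan-1-one
Conditions: TESOTf, 2,6-lutidine, CH2Cl2, −78 → 0 °C
Reagents that add atoms: triethylsilyl trifluoromethanesulfonate, CC[Si](CC)(CC)OS(=O)(=O)C(F)(F)F
Why: O-silylation of the hindered tertiary alcohol with a silyl triflate; the ether prevents alkoxide formation next to the bromide (ring contraction or methyl shift) in the basic steps that follow, and any enol silane formed at the acetyl group is hydrolysed on work-up.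

Step 6
Reactants: 6 1-[(1S,3R,4S)-3-bromo-4-methyl-4-(triethylsilyloxy)cyclohexyl]ethan-1-one
Product: 7 1-[(1R,3R,4S)-3-bromo-4-methyl-4-(triethylsilyloxy)cyclohexyl]ethan-1-one (acetyl cis to Br and to the silyloxy group)
Conditions: K2CO3, MeOH, rt; recovered 6 is resubmitted
Reagents that add atoms: none
Why: Base-mediated epimerisation through the acetyl enolate under thermodynamic control: after inversion at the acetyl-bearing carbon the ring can place acetyl, bromine and methyl equatorial with only the silyloxy group axial, whereas 6 must carry either axial bromine and methyl or an axial acetyl group, so 7 should predominate.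

Step 7
Reactants: 7 1-[(1R,3R,4S)-3-bromo-4-methyl-4-(triethylsilyloxy)cyclohexyl]ethan-1-one
Product: 8 {[(1S,2R,4R)-2-bromo-1-methyl-4-(prop-1-en-2-yl)cyclohexyl]oxy}triethylsilane
Conditions: Ph3PCH3Br, KOtBu, THF, 0 °C → rt
Reagents that add atoms: methyltriphenylphosphonium bromide, C[P+](c1ccccc1)(c1ccccc1)c1ccccc1.[Br-]
Why: Wittig methylenation of the methyl ketone; the α-stereocentre is already in its thermodynamic configuration, so the basic ylide should not erode it, and it is fixed once the carbonyl is gone.

Step 8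
Reactants: 8 {[(1S,2R,4R)-2-bromo-1-methyl-4-(prop-1-en-2-yl)cyclohexyl]oxy}triethylsilane
Product: 9 {[(1S,2R,4R)-2-bromo-4-(3-chloroprop-1-en-2-yl)-1-methylcyclohexyl]oxy}triethylsilane
Conditions: Ca(OCl)2, solid CO2, CH2Cl2–H2O, 0 °C
Reagents that add atoms: calcium hypochlorite, [Ca+2].[O-]Cl.[O-]Cl
Why: Ene-type allylic chlorination by HOCl: the only alkene is chlorinated at its terminal carbon with shift of the double bond into the former methyl group, the usual outcome for terpene isopropenyl groups, and no stereocentre is touched.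

Step 9
Reactants: 10 (E)-1,2-bis(tributylstannyl)ethene; 11 acetyl chloride
Product: 12 (E)-4-(tributylstannyl)but-3-en-2-one
Conditions: AlCl3 (1 equiv), CH2Cl2, −78 °C
Reagents that add atoms: none
Why: Friedel–Crafts-type acyl-destannylation: the acylium ion substitutes one C–Sn bond at the ipso carbon with retention of the E geometry, and the electron-poor product does not react a second time.

Step 10
Reactants: 12 (E)-4-(tributylstannyl)but-3-en-2-one
Product: 13 (E)-tributyl[3-(triisopropylsilyloxy)buta-1,3-dien-1-yl]stannane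
Conditions: TIPSOTf, Et3N (excess), CH2Cl2, 0 °C
Reagents that add atoms: triisopropylsilyl trifluoromethanesulfonate, CC(C)[Si](C(C)C)(C(C)C)OS(=O)(=O)C(F)(F)F
Why: Soft enolisation and O-silylation; the methyl group is the only enolisable position, so the 2-silyloxydiene forms regiospecifically, and excess amine protects the C–Sn bond from protodestannylation.

Step 11
Reactants: 9 {[(1S,2R,4R)-2-bromo-4-(3-chloroprop-1-en-2-yl)-1-methylcyclohexyl]oxy}triethylsilane; 13 (E)-tributyl[3-(triisopropylsilyloxy)buta-1,3-dien-1-yl]stannane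
Product: 14 {[(1S,2R,4R)-2-bromo-1-methyl-4-[(4E)-6-(triisopropylsilyloxy)hepta-1,4,6-trien-2-yl]cyclohexyl]oxy}triethylsilane
Conditions: Pd2(dba)3 (2.5 mol %), tri(2-furyl)phosphine (10 mol %), THF, 50 °C
Reagents that add atoms: none
Why: Stille allyl–alkenyl coupling: zerovalent palladium inserts only into the allylic C–Cl bond (the hindered secondary alkyl bromide is inert), the 2-substituted π-allyl has equivalent termini, and transmetalation and reductive elimination keep the E geometry, giving the skipped diene under neutral conditions.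

Step 12
Reactants: 14 {[(1S,2R,4R)-2-bromo-1-methyl-4-[(4E)-6-(triisopropylsilyloxy)hepta-1,4,6-trien-2-yl]cyclohexyl]oxy}triethylsilane; 1 methyl vinyl ketone
Product: 15 1-[(1R,2S)-2-{2-[(1R,3R,4S)-3-bromo-4-methyl-4-(triethylsilyloxy)cyclohexyl]prop-2-en-1-yl}-4-(triisopropylsilyloxy)cyclohex-3-en-1-yl]ethan-1-one (acetyl on C4 and side chain on C3 cis)
Conditions: (S)-3,3-diphenyl-1-(o-tolyl)tetrahydro-1H,3H-pyrrolo[1,2-c][1,3,2]oxazaborole (20 mol %), HNTf2 (20 mol %), methyl vinyl ketone (3 equiv), CH2Cl2, −78 → −40 °C; Et3N quench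
Reagents that add atoms: none
Why: Methyl vinyl ketone bound s-trans to the boron cation is LUMO-lowered and adds to the silyloxydiene in a concerted, asynchronous [4+2] cycloaddition in which C5–C6 (enone β-carbon to the diene CH2 terminus) forms ahead of C3–C4. The closest known reaction is the oxazaborolidinium-catalysed Diels–Alder reaction of 2-(triisopropylsilyloxy)-1,3-dienes with vinyl ketones and acrylates. Ring A, a six-membered carbocycle, is closed by this intermolecular cycloaddition with no tether, and leaves the C1=C2 enol silane. The configuration at C4 follows from the enone face left open by the catalyst; C3 follows from the E geometry of the diene and the endo transition state, which places acetyl and side chain cis. The step needs regioselectivity, secured because the silyloxy group (para-directing) and the alkyl terminus (ortho-directing) both send the acetyl-bearing carbon to C4, and it needs catalyst control over the ring-B stereocentres, which are four atoms away from the reacting diene. The isolated 1,1-disubstituted alkene and both silyl ethers should survive at −78 °C because the silyloxydiene is by far the most nucleophilic π system.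

Step 13
Reactants: 15 cis-acetyl cycloadduct
Product: 16 1-[(1S,2S)-2-{2-[(1R,3R,4S)-3-bromo-4-methyl-4-(triethylsilyloxy)cyclohexyl]prop-2-en-1-yl}-4-(triisopropylsilyloxy)cyclohex-3-en-1-yl]ethan-1-one (acetyl and side chain trans)
Conditions: K2CO3, MeOH–THF, rt; recovered 15 is resubmitted
Reagents that add atoms: none
Why: Base-mediated epimerisation α to the acetyl group under thermodynamic control moves the acetyl group to the pseudo-equatorial position trans to the C3 side chain; C3 is not acidic and the triisopropylsilyl enol ether tolerates the mild base.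

Step 14
Reactants: 16 trans-acetyl enol silane
Product: 17 {[(3R,4S)-3-{2-[(1R,3R,4S)-3-bromo-4-methyl-4-(triethylsilyloxy)cyclohexyl]prop-2-en-1-yl}-4-(prop-1-en-2-yl)cyclohex-1-en-1-yl]oxy}triisopropylsilane
Conditions: Ph3PCH3Br, KOtBu, THF, 0 °C → rt
Reagents that add atoms: methyltriphenylphosphonium bromide, C[P+](c1ccccc1)(c1ccccc1)c1ccccc1.[Br-]
Why: Wittig methylenation turns the acetyl group into the isopropenyl group of the target and fixes C4, which is already in its thermodynamic trans configuration.

Step 15
Reactants: 17 ring-A enol silane with isopropenyl on C4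
Product: 19 (2S,3R,4S)-3-{2-[(1R,3R,4S)-3-bromo-4-methyl-4-(triethylsilyloxy)cyclohexyl]prop-2-en-1-yl}-4-(prop-1-en-2-yl)-2-(triisopropylsilyloxy)cyclohexan-1-one, via silyloxy oxirane 18 (not isolated)
Conditions: mCPBA (1.05 equiv), NaHCO3, CH2Cl2, −40 → 0 °C, then rt
Reagents that add atoms: 3-chloroperoxybenzoic acid, OOC(=O)c1cccc(Cl)c1
Why: Rubottom oxidation: the peracid should epoxidise the electron-rich enol silane much faster than the two 1,1-disubstituted alkenes and from the face anti to the neighbouring C3 side chain, and opening of the silyloxy oxirane with 1,4-shift of silicon gives the C1 ketone with the C2 silyloxy group equatorial and trans to C3.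

Step 16
Reactants: 19 α-silyloxy ketone
Product: 20 (3R,4S,5R,6S)-5-{2-[(1R,3R,4S)-3-bromo-4-methyl-4-(triethylsilyloxy)cyclohexyl]prop-2-en-1-yl}-6-(prop-1-en-2-yl)-4-(triisopropylsilyloxy)-1-oxaspiro[2.5]octane (epoxide CH2 axial and cis to the C2 silyloxy group, epoxide O equatorial)
Conditions: Me3SI, n-BuLi, THF, −10 °C; then 19, −10 → 0 °C
Reagents that add atoms: trimethylsulfonium iodide, C[S+](C)C.[I-]
Why: Corey–Chaykovsky epoxidation: the small, irreversibly adding dimethylsulfonium methylide attacks the cyclohexanone along the axial trajectory (the face of the axial hydrogens on C3 and C5), so the new C–C bond is axial and the oxygen equatorial at C1.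

Step 17
Reactants: 20 spiro-epoxide
Product: 21 (1S,2S,3R,4S)-3-{2-[(1R,3R,4S)-3-bromo-4-methyl-4-(triethylsilyloxy)cyclohexyl]prop-2-en-1-yl}-1-methyl-4-(prop-1-en-2-yl)-2-(triisopropylsilyloxy)cyclohexan-1-ol
Conditions: LiAlH4, THF, 0 °C
Reagents that add atoms: none
Why: Hydride opens the epoxide by SN2 attack at its unhindered CH2 and gives the tertiary alcohol with axial methyl and equatorial hydroxyl; the ring-B bromide, secondary, equatorial and next to a quaternary carbon, should not be displaced at 0 °C.

Step 18
Reactants: 21 bis-silyl ether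
Product: 22 (1S,2S,3R,4S)-3-{2-[(1R,3R,4S)-3-bromo-4-hydroxy-4-methylcyclohexyl]prop-2-en-1-yl}-1-methyl-4-(prop-1-en-2-yl)cyclohexane-1,2-diol (target)
Conditions: HF·pyridine, pyridine, THF, 0 °C → rt
Reagents that add atoms: none
Why: Fluoride-mediated cleavage of both silyl ethers under buffered, weakly acidic conditions avoids a free alkoxide next to the bromide and leaves the two 1,1-disubstituted alkenes alone.

**Compound list**

1 | methyl vinyl ketone | CC(=O)C=C | starting material
2 | 2-(triisopropylsilyloxy)buta-1,3-diene | C=CC(=C)O[Si](C(C)C)(C(C)C)C(C)C | intermediate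
3 | (S)-1-[4-(triisopropylsilyloxy)cyclohex-3-en-1-yl]ethan-1-one | CC(=O)[C@H]1CCC(O[Si](C(C)C)(C(C)C)C(C)C)=CC1 | intermediate
4 | (2R,4S)-4-acetyl-2-bromocyclohexan-1-one | CC(=O)[C@H]1CCC(=O)[C@H](Br)C1 | intermediate
5 | 1-[(1S,3R,4S)-3-bromo-4-hydroxy-4-methylcyclohexyl]ethan-1-one | CC(=O)[C@H]1CC[C@](C)(O)[C@H](Br)C1 | intermediate
6 | 1-[(1S,3R,4S)-3-bromo-4-methyl-4-(triethylsilyloxy)cyclohexyl]ethan-1-one | CC(=O)[C@H]1CC[C@](C)(O[Si](CC)(CC)CC)[C@H](Br)C1 | intermediate
7 | 1-[(1R,3R,4S)-3-bromo-4-methyl-4-(triethylsilyloxy)cyclohexyl]ethan-1-one | CC(=O)[C@@H]1CC[C@](C)(O[Si](CC)(CC)CC)[C@H](Br)C1 | intermediate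
8 | {[(1S,2R,4R)-2-bromo-1-methyl-4-(prop-1-en-2-yl)cyclohexyl]oxy}triethylsilane | CC(=C)[C@@H]1CC[C@](C)(O[Si](CC)(CC)CC)[C@H](Br)C1 | intermediate
9 | {[(1S,2R,4R)-2-bromo-4-(3-chloroprop-1-en-2-yl)-1-methylcyclohexyl]oxy}triethylsilane | ClCC(=C)[C@@H]1CC[C@](C)(O[Si](CC)(CC)CC)[C@H](Br)C1 | intermediate
10 | (E)-1,2-bis(tributylstannyl)ethene | CCCC[Sn](CCCC)(CCCC)/C=C/[Sn](CCCC)(CCCC)CCCC | starting material
11 | acetyl chloride | CC(=O)Cl | starting material
12 | (E)-4-(tributylstannyl)but-3-en-2-one | CC(=O)/C=C/[Sn](CCCC)(CCCC)CCCC | intermediate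
13 | (E)-tributyl[3-(triisopropylsilyloxy)buta-1,3-dien-1-yl]stannane | C=C(O[Si](C(C)C)(C(C)C)C(C)C)/C=C/[Sn](CCCC)(CCCC)CCCC | intermediate
14 | {[(1S,2R,4R)-2-bromo-1-methyl-4-[(4E)-6-(triisopropylsilyloxy)hepta-1,4,6-trien-2-yl]cyclohexyl]oxy}triethylsilane (key-step precursor) | C=C(O[Si](C(C)C)(C(C)C)C(C)C)/C=C/CC(=C)[C@@H]1CC[C@](C)(O[Si](CC)(CC)CC)[C@H](Br)C1 | intermediate
15 | ring-A cycloadduct, acetyl (C4) and side chain (C3) cis (key-step product) | C=C(C[C@@H]1[C@H](C(C)=O)CCC(O[Si](C(C)C)(C(C)C)C(C)C)=C1)[C@@H]2CC[C@](C)(O[Si](CC)(CC)CC)[C@H](Br)C2 | intermediate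
16 | C4 epimer of 15, acetyl and side chain trans | C=C(C[C@@H]1[C@@H](C(C)=O)CCC(O[Si](C(C)C)(C(C)C)C(C)C)=C1)[C@@H]2CC[C@](C)(O[Si](CC)(CC)CC)[C@H](Br)C2 | intermediate
17 | ring-A enol silane with isopropenyl on C4 | C=C(C[C@@H]1[C@@H](C(C)=C)CCC(O[Si](C(C)C)(C(C)C)C(C)C)=C1)[C@@H]2CC[C@](C)(O[Si](CC)(CC)CC)[C@H](Br)C2 | intermediate
18 | C1-silyloxy C1/C2 oxirane, epoxide oxygen trans to the C3 side chain | C=C(C[C@@H]1[C@@H](C(C)=C)CC[C@@]3(O[Si](C(C)C)(C(C)C)C(C)C)O[C@@H]13)[C@@H]2CC[C@](C)(O[Si](CC)(CC)CC)[C@H](Br)C2 | intermediate (not isolated)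
19 | C1 ketone with equatorial C2 triisopropylsilyloxy group | C=C(C[C@@H]1[C@@H](C(C)=C)CCC(=O)[C@H]1O[Si](C(C)C)(C(C)C)C(C)C)[C@@H]2CC[C@](C)(O[Si](CC)(CC)CC)[C@H](Br)C2 | intermediate
20 | C1 spiro-epoxide, CH2 axial | C=C(C[C@@H]1[C@@H](C(C)=C)CC[C@@]3(CO3)[C@H]1O[Si](C(C)C)(C(C)C)C(C)C)[C@@H]2CC[C@](C)(O[Si](CC)(CC)CC)[C@H](Br)C2 | intermediate
21 | C1 tertiary alcohol (axial methyl), C2 silyl ether | C=C(C[C@@H]1[C@@H](C(C)=C)CC[C@](C)(O)[C@H]1O[Si](C(C)C)(C(C)C)C(C)C)[C@@H]2CC[C@](C)(O[Si](CC)(CC)CC)[C@H](Br)C2 | intermediate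
22 | CNP0422107.2 | C=C(C[C@@H]1[C@@H](C(C)=C)CC[C@](C)(O)[C@H]1O)[C@@H]2CC[C@](C)(O)[C@H](Br)C2 | target

**Step count and risks**

Total step count: 18. Longest linear sequence: 16 steps (steps 1–8, then 11–18).

Steps most likely to fail:

1. Step 12. Facial control at C3 may erode, because the monodentate methyl ketone can bind the boron cation in two orientations and the silyl dienol ether can add in a stepwise Mukaiyama–Michael mode; the strongly acidic catalyst may also strip the dienol silyl group. Fallback, from 14 back to 15: the acetyl group is no longer brought in by the dienophile but built afterwards. Compound 14 is combined with 2,2,2-trifluoroethyl acrylate, the dienophile class for which this boron catalyst family is best established with 2-silyloxydienes, under the catalyst enantiomer that gives the same sense at C3 (CH2Cl2, −78 °C). This should give the cis trifluoroethyl ester F1. Exchange with MeNH(OMe)·HCl and i-PrMgCl (THF, −20 °C) gives the N-methoxy-N-methylamide F2, and MeMgBr (THF, 0 °C) then gives methyl ketone 15. Any epimerisation at C4 on the way is harmless, since step 13 equilibrates that centre.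

2. Step 15. Oxygen may be delivered to the wrong face of the enol silane, since the only directing element is the pseudo-equatorial C3 side chain. Fallback, from 17 to 22: C2 is set by ketone reduction instead of by enol-ether oxidation. Material that passes through the diastereomeric silyloxy oxirane F3 to the C2-epimeric silyloxy ketone F4 is not discarded but carried through steps 16–18 unchanged. The ylide still enters axially at C1, because the axial C2–O bond is anti to that trajectory, giving spiro-epoxide F5, then tertiary alcohol F6 and, after desilylation, the 2-epi-triol F7. Its only secondary hydroxyl is oxidised with DMP (CH2Cl2, NaHCO3, 0 °C) to the 2-ketone F8. NaBH4 (MeOH, −20 °C) then delivers hydride axially, away from the axial C1 methyl group, and should give the equatorial C2 alcohol, which is 22.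

3. Step 6. The equilibrium may be insufficiently biased, and the acetyl enolate may displace the γ-bromide irreversibly (cyclopropane formation) or the base may cause elimination. Fallback, from 5 to 7: the epimerisation is moved before silylation and run through the enol instead of the enolate. Compound 5 is treated with catalytic p-TsOH·H2O in benzene at 40 °C; no carbanion is formed, and the small free hydroxyl group is easier to place axial, which should increase the preference for the hydroxy ketone F9 (acetyl cis to Br and OH). Silylation of F9 as in step 5 (TESOTf, 2,6-lutidine) gives 7.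

**Further compounds**

F1 | step 12 | 2,2,2-trifluoroethyl ester analogue of 15 (ester on C4 cis to the C3 side chain) | C=C(C[C@@H]1[C@H](C(=O)OCC(F)(F)F)CCC(O[Si](C(C)C)(C(C)C)C(C)C)=C1)[C@@H]2CC[C@](C)(O[Si](CC)(CC)CC)[C@H](Br)C2
F2 | step 12 | N-methoxy-N-methylamide analogue of 15 | C=C(C[C@@H]1[C@H](C(=O)N(C)OC)CCC(O[Si](C(C)C)(C(C)C)C(C)C)=C1)[C@@H]2CC[C@](C)(O[Si](CC)(CC)CC)[C@H](Br)C2
F3 | step 15 | diastereomer of 18 with the epoxide oxygen cis to the C3 side chain | C=C(C[C@@H]1[C@@H](C(C)=C)CC[C@]3(O[Si](C(C)C)(C(C)C)C(C)C)O[C@H]13)[C@@H]2CC[C@](C)(O[Si](CC)(CC)CC)[C@H](Br)C2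
F4 | step 15 | C2 epimer of 19 (axial silyloxy group) | C=C(C[C@@H]1[C@@H](C(C)=C)CCC(=O)[C@@H]1O[Si](C(C)C)(C(C)C)C(C)C)[C@@H]2CC[C@](C)(O[Si](CC)(CC)CC)[C@H](Br)C2
F5 | step 15 | C2 epimer of 20 | C=C(C[C@@H]1[C@@H](C(C)=C)CC[C@@]3(CO3)[C@@H]1O[Si](C(C)C)(C(C)C)C(C)C)[C@@H]2CC[C@](C)(O[Si](CC)(CC)CC)[C@H](Br)C2
F6 | step 15 | C2 epimer of 21 | C=C(C[C@@H]1[C@@H](C(C)=C)CC[C@](C)(O)[C@@H]1O[Si](C(C)C)(C(C)C)C(C)C)[C@@H]2CC[C@](C)(O[Si](CC)(CC)CC)[C@H](Br)C2
F7 | step 15 | C2 epimer of 22 (2-epi-triol) | C=C(C[C@@H]1[C@@H](C(C)=C)CC[C@](C)(O)[C@@H]1O)[C@@H]2CC[C@](C)(O)[C@H](Br)C2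
F8 | step 15 | 2-ketone: ring-A C1 tertiary alcohol with C2 carbonyl | C=C(C[C@@H]1[C@@H](C(C)=C)CC[C@](C)(O)C1=O)[C@@H]2CC[C@](C)(O)[C@H](Br)C2
F9 | step 6 | 1-[(1R,3R,4S)-3-bromo-4-hydroxy-4-methylcyclohexyl]ethan-1-one | CC(=O)[C@@H]1CC[C@](C)(O)[C@H](Br)C1
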